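## Structural features

The target is (2S,3S)-2-(3,4-dihydroxyphenyl)-3-(4-hydroxy-2-oxo-2H-pyran-6-yl)-6-[(E)-2-(4-hydroxyphenyl)ethenyl]-2,3-dihydro-4H-furo[3,2-c]pyran-4-one. Its core is an α-pyranone (ring A: C3a, C4, O5, C6, C7, C7a) that shares the C3a=C7a bond with a dihydrofuran (ring B: O1, C2, C3, C3a, C7a). Ring A carries an (E)-4-hydroxystyryl arm at C6, C2 carries a catechol ring, and C3 is bonded to C6 of a second, free 4-hydroxy-2-pyranone (ring C). The only stereocentres are the neighbouring carbons C2 and C3, both S, with the catechol and ring C trans across ring B. Fragile parts are the catechol (oxidation as the catecholate), the two vinylogous acid or ester pyranones, the styrene (no hydrogenation), the benzylic C2–O1 bond whose leaving group is a vinylogous carboxylate, and the C3–H between ring A and ring C, whose removal could epimerise C3 or open ring B. The real difficulty is the absolute configuration of the C2/C3 pair, set between three oxygenated π-systems that tolerate neither strong base, strong acid nor reduction. The key step uses the fact that O1–C7a=C3a is simply the enol of a 4-hydroxy-2-pyranone, that C3 is at the aldehyde oxidation level and that C2 is a single benzylic carbon. Ring B is therefore the sum of a four-atom unit O1–C7a=C3a–C3 (a 3-alkylidenepyran-2,4-dione) and a one-carbon benzylic ylide.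

## Logic of the disconnections

21 ⇒ 20. The three phenolic O–H bonds become O–Si bonds and the ring-C O–H becomes an O–CH2CH2SiMe3 bond. The free catechol, phenol and vinylogous acid would be deprotonated, alkylated or oxidised under basic ylide conditions, and all four masks answer to fluoride. The gain is a lipophilic, non-acidic intermediate. The forward step must stay near neutral so that C3–H and the C2–O1 bond are left alone.

20 ⇒ 9 + 17 (through 18 and 19). Both bonds to C2 are cut: C2–C3 and O1–C2. This removes ring B and both stereocentres at once and leaves an achiral bis-pyranone holding the aldehyde-level carbon plus a one-carbon benzylic donor that carries all the chiral information. The forward step must add the benzylic carbon to the exocyclic carbon of 18 in conjugate fashion, close the ring through oxygen with loss of 16, select one ylide face and give the trans ring, under a base that spares aryl silyl ethers.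

9 ⇒ 5 + 7 (through 8). The C–C bond between C3 of ring A and the methine carbon is cut, together with the C–S bond. The methine is an aldehyde carbon next to the most nucleophilic carbon of a vinylogous acid, so this is a Knoevenagel-type bond made by way of 8; the sulfonyl group only keeps 18, which cannot be isolated, in a storable form. Two pyranones of similar size result. The forward step must put sulfinate on the methine carbon faster than a second molecule of 5 can attack it.

5 ⇒ 3 + 2 (through 4), and 2 ⇒ 1. The styryl C=C bond is cut to a methyl carbanion and an aldehyde, then the O–Si bond of 2. This leads to two commercial compounds. The forward step must form the bond at the methyl group and not at C3 (hence the dianion) and must give the E alkene, which conjugation secures on dehydration.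

7 ⇒ 6 ⇒ 3. The formyl C=O is traced back to the methyl C–H bonds, and the ether O–C bond is cut. Both pyranone halves of 9 then come from 3. The oxidation must stop at the aldehyde, and the alkylation must go to the 4-oxygen and not to C3 or the lactone oxygen.

17 ⇒ 13 + 16. The benzylic C–S bond is cut, separating the recoverable chiral controller from the aryl part. The forward alkylation has to cope with a hindered sulfide and an easily ionised benzylic bromide.

13 ⇒ 12 ⇒ 11 ⇒ 10. C–Br, then the carbinol C–H, then two O–Si bonds are cut: plain functional-group changes back to a commercial aldehyde. Each forward step must leave the silyl ethers in place.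

16 ⇒ 15 ⇒ 14. Both C–S bonds are cut. Each forward displacement inverts, so the (2R,5R) diol gives the (2S,5S) thiolane; the step must be clean SN2 without elimination.

## Other disconnections considered

Alternative 1: The cut is the C3–C3a bond, made by a 1,2-shift with ring contraction. A flavanone analogue built on a 6-methyl-2-pyranone, (2S)-2-[3,4-bis(benzyloxy)phenyl]-7-methyl-2,3-dihydro-4H,5H-pyrano[4,3-b]pyran-4,5-dione A1, would be treated with PhI(OH)OTs in trimethyl orthoformate. The ketone becomes its methyl enol ether, trivalent iodine attacks the methylene carbon, and the ring-fusion pyranone carbon migrates to it as iodobenzene leaves, giving methyl (2S,3S)-2-[3,4-bis(benzyloxy)phenyl]-6-methyl-4-oxo-2,3-dihydro-4H-furo[3,2-c]pyran-3-carboxylate A2.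
- In favour: the ring contraction is an established reaction type in the flavanone series, the trans ring follows from the migration geometry, and A1 comes from cheap materials.
- Against: the migrating carbon bears a lactone carbonyl and is less electron-rich than the alkoxyaryl carbon of a true flavanone, so α-methoxylation or dehydrogenation may compete. A2 lacks both ring C and the styryl arm. Ring C must be grown from the ester at a C3–H that is α to a carbonyl and β to a vinylogous carboxylate leaving group. The styryl arm needs a base-mediated condensation at the 6-methyl group. The benzyl ethers cannot be hydrogenolysed next to the styrene. C2 needs its own asymmetric oxa-Michael step, which is reversible.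
- Comparison: on structure the chosen plan forms ring B last from complete pieces, whereas here ring B comes first and most of the molecule is added afterwards. On mechanism the alternative is the equal or the better of the chosen plan for relative configuration and for precedent of the ring-forming event; for absolute configuration it is no more secure. On step economy it is clearly poorer (seven or more operations after the key step against one).

Alternative 2: The cuts are C7–C7a and O5–C6, the two bonds that close ring A. (4R,5S)-5-[3,4-bis(tert-butyldimethylsilyloxy)phenyl]-4-[(4-methoxybenzyloxy)methyl]-4,5-dihydrofuran-3-carboxylic acid A3 and dimethylsulfoxonium (E)-2-oxo-4-[4-(tert-butyldimethylsilyloxy)phenyl]but-3-enylide A4 would be combined with [Cp*RhCl2]2, AgSbF6 and NaOAc. Carboxylate-directed metalation of the vinylic C–H by trivalent rhodium, carbene insertion and lactonisation onto the ketone would give (2S,3R)-2-[3,4-bis(tert-butyldimethylsilyloxy)phenyl]-3-[(4-methoxybenzyloxy)methyl]-6-[(E)-4-(tert-butyldimethylsilyloxy)styryl]-2,3-dihydro-4H-furo[3,2-c]pyran-4-one A5 (same spatial arrangement as the target; the descriptor at C3 changes with the substituent).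
- In favour: ring A and the styryl arm arrive together in one convergent step, and the key step creates no stereocentre.
- Against: A3 is a β-alkoxyacrylic acid whose dihydrofuran may open or aromatise in a cationic rhodium and silver medium. The enone of A4 is a competing ligand and acceptor. A5 still lacks ring C: PMB removal, oxidation to a β-oxygenated aldehyde (elimination risk), four-carbon extension and cyclisation add five or more steps. A3 needs an enantioselective synthesis of its own.
- Comparison: on structure, the alternative is the equal or the better of the chosen plan in how it introduces the styrylpyranone (late, with no dianion aldol). On mechanism it separates stereochemistry from ring formation, an advantage in predictability, but C–H annulation on this substrate class is no less speculative than the ylide annulation. On step economy it is much poorer.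

Alternative 3: The cuts are C2–C3 and O1–C7a. The boron enolate (Bu2BOTf, iPr2NEt) of (S)-4-benzyl-3-{2-[4-chloro-2-oxo-6-((E)-4-(tert-butyldimethylsilyloxy)styryl)-2H-pyran-3-yl]acetyl}oxazolidin-2-one A6 would add to 3,4-bis(tert-butyldimethylsilyloxy)benzaldehyde A7 in an Evans syn-aldol. After release of boron the C2 alkoxide would displace chloride by addition–elimination, giving (S)-4-benzyl-3-{(2S,3S)-2-[3,4-bis(tert-butyldimethylsilyloxy)phenyl]-4-oxo-6-[(E)-4-(tert-butyldimethylsilyloxy)styryl]-2,3-dihydro-4H-furo[3,2-c]pyran-3-carbonyl}oxazolidin-2-one A8.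
- In favour: it has the same two-bond logic around ring B with reversed polarity at C2. The closed aldol transition state is well understood: the syn-aldol of the (S)-auxiliary maps onto (2S,3S), and a syn-aldol closes to the trans ring.
- Against: the aldolate of an aryl-acetyl-type imide is prone to retro-aldol. In A8 the C3–H is α to the imide and β to the vinylogous carboxylate O1, so E1cB ring opening threatens. The amine base or the enolate may attack the chloropyranone. Ring C must still be built from the imide in three to four steps on that labile centre.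
- Comparison: on structure it is equal in forming ring B on a finished ring A, but ring C is missing. On mechanism its stereocontrol is better founded than the unproven face selection of the ylide, and this is a point where the alternative is the better plan. The stoichiometric, recoverable chiral controller is an equal point. On step economy it is poorer by three to five steps.

Key step: step 12

## Remarks and assumptions

- Descriptors: the target and 20 are (2S,3S), trans. The (2R,5R) diol gives the (2S,5S) thiolane because both displacements invert.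
- Protecting groups: the three phenols are masked as triisopropylsilyl ethers instead of tert-butyldimethylsilyl ethers. Aryl tert-butyldimethylsilyl ethers are cleaved by carbonate bases, and step 12 uses Cs2CO3. The triisopropylsilyl ethers should also tolerate LiN(iPr)2, p-TsOH and sulfinic acid, and still fall to fluoride. The skeletons of the key-step precursor and product are unchanged.
- Assumption: the sense of induction of ylide 19 is taken from the accepted model for epoxidation with C2-symmetric 2,5-dimethylthiolane benzylides (face choice, then inversion); because the CIP ranking of aryl and neighbouring carbon is reversed in a dihydrofuran, the (2S,5S) thiolane is predicted to give 2S. If the acceptor reverses this, (2S,5S)-hexane-2,5-diol replaces 14 and nothing else changes.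

## Route

Step 1
Reactants: 1 4-hydroxybenzaldehyde
Product: 2 4-[(triisopropylsilyl)oxy]benzaldehyde
Conditions: iPr3SiCl, imidazole, DMF, rt
Reagents that add atoms: chlorotriisopropylsilane, CC(C)[Si](Cl)(C(C)C)C(C)C
Why: Silylation of a phenol with a silyl chloride and imidazole; the bulky silyl group is chosen because it survives the carbonate base of step 12 and the acids of steps 2 and 5.

Step 2
Reactants: 3 4-hydroxy-6-methyl-2H-pyran-2-one; 2 4-[(triisopropylsilyl)oxy]benzaldehyde
Product: 5 4-hydroxy-6-[(E)-2-{4-[(triisopropylsilyl)oxy]phenyl}ethenyl]-2H-pyran-2-one, via racemic aldol adduct 4 (not isolated)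
Conditions: LiN(iPr)2 (2.2 equiv), THF–DMPU, −78 °C; 2, −78 → −20 °C; AcOH; crude 4, p-TsOH·H2O (10 mol %), toluene, 80 °C
Reagents that add atoms: none
Why: The O,C-dianion of the vinylogous acid reacts at its more basic methylene terminus in an aldol addition, and the benzylic alcohol para to a silyloxy group should ionise under acid and lose water (E1) to the conjugated, thermodynamically preferred E alkene.

Step 3
Reactants: 3 4-hydroxy-6-methyl-2H-pyran-2-one
Product: 6 6-methyl-4-[2-(trimethylsilyl)ethoxy]-2H-pyran-2-one
Conditions: Me3SiCH2CH2OH, PPh3, DIAD, THF, 0 °C → rt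
Reagents that add atoms: 2-(trimethylsilyl)ethanol, C[Si](C)(C)CCO
Why: Mitsunobu O-alkylation of the acidic 4-hydroxy-2-pyranone (pKa about 5) with a primary alcohol, a known way to 4-alkoxy-2-pyranones that avoids C3-alkylation.

Step 4
Reactants: 6 6-methyl-4-[2-(trimethylsilyl)ethoxy]-2H-pyran-2-one
Product: 7 2-oxo-4-[2-(trimethylsilyl)ethoxy]-2H-pyran-6-carbaldehyde
Conditions: SeO2, 1,4-dioxane, 150 °C, sealed tube
Reagents that add atoms: selenium dioxide, O=[Se]=O
Why: Riley oxidation of the vinylogously activated 6-methyl group, as known for 4-methoxy-6-methyl-2-pyranone; the 4-ether blocks the nucleophilic enol site and the C–Si bond is inert to SeO2.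

Step 5
Reactants: 5 4-hydroxy-6-[(E)-2-{4-[(triisopropylsilyl)oxy]phenyl}ethenyl]-2H-pyran-2-one; 7 2-oxo-4-[2-(trimethylsilyl)ethoxy]-2H-pyran-6-carbaldehyde
Product: 9 4-hydroxy-3-[(phenylsulfonyl){2-oxo-4-[2-(trimethylsilyl)ethoxy]-2H-pyran-6-yl}methyl]-6-[(E)-2-{4-[(triisopropylsilyl)oxy]phenyl}ethenyl]-2H-pyran-2-one (racemic), via Knoevenagel carbinol 8 (not isolated)
Conditions: PhSO2Na (3 equiv), HCO2H, THF–H2O, rt; product collected by precipitation
Reagents that add atoms: sodium benzenesulfinate, [Na+].[O-]S(=O)c1ccccc1
Why: C3 of the vinylogous acid adds to the electron-poor aldehyde (Knoevenagel-type aldol addition) to give carbinol 8, whose hydroxyl, activated by the neighbouring enol, is lost as water under the acid while benzenesulfinic acid is taken up through sulfur at the same carbon (three-component sulfonylalkylation of 1,3-dicarbonyl-type nucleophiles). Excess sulfinate should outrun attack by a second molecule of 5, and the new stereocentre is irrelevant because it is lost in step 12.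

Step 6
Reactants: 10 3,4-dihydroxybenzaldehyde
Product: 11 3,4-bis[(triisopropylsilyl)oxy]benzaldehyde
Conditions: iPr3SiCl (2.4 equiv), imidazole, DMAP (cat.), DMF, rt → 40 °C
Reagents that add atoms: chlorotriisopropylsilane, CC(C)[Si](Cl)(C(C)C)C(C)C
Why: Double silylation of a catechol under the same imidazole protocol as step 1; mild warming compensates for the crowding of the second silyl group.

Step 7
Reactants: 11 3,4-bis[(triisopropylsilyl)oxy]benzaldehyde
Product: 12 {3,4-bis[(triisopropylsilyl)oxy]phenyl}methanol
Conditions: NaBH4, THF–MeOH, 0 °C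
Reagents that add atoms: none
Why: Hydride reduction of an aryl aldehyde; low temperature and short contact keep the aryl silyl ethers from methanolysis.

Step 8
Reactants: 12 {3,4-bis[(triisopropylsilyl)oxy]phenyl}methanol
Product: 13 4-(bromomethyl)-1,2-bis[(triisopropylsilyl)oxy]benzene
Conditions: CBr4, PPh3, CH2Cl2, 0 °C; short silica plug, used at once
Reagents that add atoms: carbon tetrabromide, BrC(Br)(Br)Br
Why: Appel bromination converts the benzylic alcohol under neutral conditions, which suits both the silyl ethers and the easily ionised electron-rich benzylic bromide.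

Step 9
Reactants: 14 (2R,5R)-hexane-2,5-diol
Product: 15 (2R,5R)-hexane-2,5-diyl dimethanesulfonate
Conditions: MsCl, Et3N, CH2Cl2, −10 → 0 °C
Reagents that add atoms: methanesulfonyl chloride, CS(=O)(=O)Cl
Why: O-sulfonylation of the secondary alcohols; no C–O bond is broken, so both centres keep their configuration.

Step 10
Reactants: 15 (2R,5R)-hexane-2,5-diyl dimethanesulfonate
Product: 16 (2S,5S)-2,5-dimethylthiolane
Conditions: Na2S·9H2O, DMSO, rt; distillation
Reagents that add atoms: sodium sulfide (used as the nonahydrate), [Na+].[Na+].[S-2]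
Why: Two SN2 displacements by sulfur (the second a 5-exo-tet closure) each invert, so the (2R,5R) dimesylate should give the trans (2S,5S) thiolane.

Step 11
Reactants: 13 4-(bromomethyl)-1,2-bis[(triisopropylsilyl)oxy]benzene; 16 (2S,5S)-2,5-dimethylthiolane
Product: 17 (2S,5S)-1-{3,4-bis[(triisopropylsilyl)oxy]benzyl}-2,5-dimethylthiolan-1-ium tetrafluoroborate
Conditions: AgBF4, CH2Cl2, 0 °C → rt, dark
Reagents that add atoms: silver tetrafluoroborate, [Ag+].F[B-](F)(F)F
Why: S-alkylation of the sulfide, driven by precipitation of AgBr, gives the salt with a non-nucleophilic counter-ion; sulfur is not a stereocentre because the thiolane is C2-symmetric.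

Step 12
Reactants: 9 4-hydroxy-3-[(phenylsulfonyl){2-oxo-4-[2-(trimethylsilyl)ethoxy]-2H-pyran-6-yl}methyl]-6-[(E)-2-{4-[(triisopropylsilyl)oxy]phenyl}ethenyl]-2H-pyran-2-one; 17 (2S,5S)-1-{3,4-bis[(triisopropylsilyl)oxy]benzyl}-2,5-dimethylthiolan-1-ium tetrafluoroborate
Product: 20 (2S,3S)-2-{3,4-bis[(triisopropylsilyl)oxy]phenyl}-3-{2-oxo-4-[2-(trimethylsilyl)ethoxy]-2H-pyran-6-yl}-6-[(E)-2-{4-[(triisopropylsilyl)oxy]phenyl}ethenyl]-2,3-dihydro-4H-furo[3,2-c]pyran-4-one, via alkylidenepyrandione 18 (not isolated), via sulfonium benzylide 19 (not isolated)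
Conditions: 17 (1.5 equiv), Cs2CO3 (3 equiv), 4 Å MS, CH2Cl2–MeCN, −20 → 0 °C, dark
Reagents that add atoms: none
Why: Proposed new method: Cs2CO3 removes the acidic 4-OH proton of 9 and the pyronate expels benzenesulfinate (E1cB) to release 18, while the same base turns 17 into the semistabilised benzylide 19; the closest known reaction type is the (4+1) annulation of sulfone-derived ortho-quinone methides with sulfonium ylides to trans-2,3-dihydrobenzofurans, next to ylide annulations of 4-hydroxycoumarin–aldehyde condensation products. The ylide carbon of 19 should add to the exocyclic carbon of 18, the position activated by both ring carbonyl groups, forming C2–C3 and a betaine in which the 4-oxygen of the pyrandione enolate sits five atoms from the sulfonium-bearing carbon. That oxygen then attacks the benzylic carbon from the side opposite sulfur (5-exo-tet), 16 leaves, C2 is inverted and ring B is closed through O1–C2; closure through the 4-oxygen and not the lactone carbonyl oxygen is expected because it gives the conjugated 2-pyranone. C2 is under reagent control: the two conformers of the C2-symmetric ylide are identical, one methyl group screens one face of the carbanion, and attack on the open face followed by inversion is predicted to give 2S. C3 is set relative to C2: addition of a semistabilised ylide is reversible, the anti betaine closes fastest because the aryl group and ring C avoid each other, and a cis isomer could still epimerise at the acidic C3–H to the trans compound without touching C2. Chemoselectivity comes from the substrate: the aldehyde carbon is stored in the sulfone so no epoxide can form, ring C is a far weaker acceptor than the alkylidenedione, and ring A is a pyronate before release of 18 and an enolate after the addition, so its styryl group is no acceptor. The step needs conjugate addition to win over benzylation of the pyronate or of sulfinate by 17 and needs high face selectivity; low temperature, slow release of 18 and an excess of 17 serve both.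

Step 13
Reactants: 20 (2S,3S)-2-{3,4-bis[(triisopropylsilyl)oxy]phenyl}-3-{2-oxo-4-[2-(trimethylsilyl)ethoxy]-2H-pyran-6-yl}-6-[(E)-2-{4-[(triisopropylsilyl)oxy]phenyl}ethenyl]-2,3-dihydro-4H-furo[3,2-c]pyran-4-one
Product: 21 (2S,3S)-2-(3,4-dihydroxyphenyl)-3-(4-hydroxy-2-oxo-2H-pyran-6-yl)-6-[(E)-2-(4-hydroxyphenyl)ethenyl]-2,3-dihydro-4H-furo[3,2-c]pyran-4-one
Conditions: Bu4NF (8 equiv), AcOH (8 equiv), THF, 0 → 40 °C, argon, dark; reversed-phase purification
Reagents that add atoms: none
Why: Fluoride cleaves the three aryl silyl ethers and attacks the trimethylsilyl group of the vinylogous 2-(trimethylsilyl)ethyl ester, which fragments to ethylene and the pyronate as such esters do; the acetic acid buffer keeps the catechol protonated and C3–H untouched, so C2 and C3 are not disturbed.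

## Compound list

1 | 4-hydroxybenzaldehyde | O=Cc1ccc(O)cc1 | starting material
2 | 4-[(triisopropylsilyl)oxy]benzaldehyde | O=Cc1ccc(O[Si](C(C)C)(C(C)C)C(C)C)cc1 | intermediate
3 | 4-hydroxy-6-methyl-2H-pyran-2-one | Cc1cc(O)cc(=O)o1 | starting material
4 | 4-hydroxy-6-(2-hydroxy-2-{4-[(triisopropylsilyl)oxy]phenyl}ethyl)-2H-pyran-2-one (racemic; not isolated) | OC(Cc1cc(O)cc(=O)o1)c1ccc(O[Si](C(C)C)(C(C)C)C(C)C)cc1 | intermediate
5 | 4-hydroxy-6-[(E)-2-{4-[(triisopropylsilyl)oxy]phenyl}ethenyl]-2H-pyran-2-one | O=c1cc(O)cc(/C=C/c2ccc(O[Si](C(C)C)(C(C)C)C(C)C)cc2)o1 | intermediate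
6 | 6-methyl-4-[2-(trimethylsilyl)ethoxy]-2H-pyran-2-one | Cc1cc(OCC[Si](C)(C)C)cc(=O)o1 | intermediate
7 | 2-oxo-4-[2-(trimethylsilyl)ethoxy]-2H-pyran-6-carbaldehyde | O=Cc1cc(OCC[Si](C)(C)C)cc(=O)o1 | intermediate
8 | 4-hydroxy-3-[hydroxy{2-oxo-4-[2-(trimethylsilyl)ethoxy]-2H-pyran-6-yl}methyl]-6-[(E)-2-{4-[(triisopropylsilyl)oxy]phenyl}ethenyl]-2H-pyran-2-one (racemic; not isolated) | O=c1cc(OCC[Si](C)(C)C)cc(C(O)c2c(O)cc(/C=C/c3ccc(O[Si](C(C)C)(C(C)C)C(C)C)cc3)oc2=O)o1 | intermediate
9 | 4-hydroxy-3-[(phenylsulfonyl){2-oxo-4-[2-(trimethylsilyl)ethoxy]-2H-pyran-6-yl}methyl]-6-[(E)-2-{4-[(triisopropylsilyl)oxy]phenyl}ethenyl]-2H-pyran-2-one (racemic) | O=c1cc(OCC[Si](C)(C)C)cc(C(c2c(O)cc(/C=C/c3ccc(O[Si](C(C)C)(C(C)C)C(C)C)cc3)oc2=O)S(=O)(=O)c2ccccc2)o1 | intermediate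
10 | 3,4-dihydroxybenzaldehyde | O=Cc1ccc(O)c(O)c1 | starting material
11 | 3,4-bis[(triisopropylsilyl)oxy]benzaldehyde | O=Cc1ccc(O[Si](C(C)C)(C(C)C)C(C)C)c(O[Si](C(C)C)(C(C)C)C(C)C)c1 | intermediate
12 | {3,4-bis[(triisopropylsilyl)oxy]phenyl}methanol | OCc1ccc(O[Si](C(C)C)(C(C)C)C(C)C)c(O[Si](C(C)C)(C(C)C)C(C)C)c1 | intermediate
13 | 4-(bromomethyl)-1,2-bis[(triisopropylsilyl)oxy]benzene | BrCc1ccc(O[Si](C(C)C)(C(C)C)C(C)C)c(O[Si](C(C)C)(C(C)C)C(C)C)c1 | intermediate
14 | (2R,5R)-hexane-2,5-diol | C[C@@H](O)CC[C@@H](C)O | starting material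
15 | (2R,5R)-hexane-2,5-diyl dimethanesulfonate | C[C@@H](OS(C)(=O)=O)CC[C@@H](C)OS(C)(=O)=O | intermediate
16 | (2S,5S)-2,5-dimethylthiolane | C[C@H]1CC[C@H](C)S1 | intermediate
17 | (2S,5S)-1-{3,4-bis[(triisopropylsilyl)oxy]benzyl}-2,5-dimethylthiolan-1-ium tetrafluoroborate | C[C@H]1CC[C@H](C)[S+]1Cc1ccc(O[Si](C(C)C)(C(C)C)C(C)C)c(O[Si](C(C)C)(C(C)C)C(C)C)c1.F[B-](F)(F)F | intermediate
18 | 3-({2-oxo-4-[2-(trimethylsilyl)ethoxy]-2H-pyran-6-yl}methylidene)-6-[(E)-2-{4-[(triisopropylsilyl)oxy]phenyl}ethenyl]-2H-pyran-2,4(3H)-dione (exocyclic alkene geometry not defined; not isolated) | O=C1OC(/C=C/c2ccc(O[Si](C(C)C)(C(C)C)C(C)C)cc2)=CC(=O)C1=Cc1cc(OCC[Si](C)(C)C)cc(=O)o1 | intermediate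
19 | (2S,5S)-2,5-dimethylthiolan-1-ium-1-yl {3,4-bis[(triisopropylsilyl)oxy]phenyl}methanide (sulfonium benzylide; not isolated) | C[C@H]1CC[C@H](C)[S+]1[CH-]c1ccc(O[Si](C(C)C)(C(C)C)C(C)C)c(O[Si](C(C)C)(C(C)C)C(C)C)c1 | intermediate
20 | (2S,3S)-2-{3,4-bis[(triisopropylsilyl)oxy]phenyl}-3-{2-oxo-4-[2-(trimethylsilyl)ethoxy]-2H-pyran-6-yl}-6-[(E)-2-{4-[(triisopropylsilyl)oxy]phenyl}ethenyl]-2,3-dihydro-4H-furo[3,2-c]pyran-4-one | O=c1cc(OCC[Si](C)(C)C)cc([C@H]2c3c(cc(/C=C/c4ccc(O[Si](C(C)C)(C(C)C)C(C)C)cc4)oc3=O)O[C@@H]2c2ccc(O[Si](C(C)C)(C(C)C)C(C)C)c(O[Si](C(C)C)(C(C)C)C(C)C)c2)o1 | intermediate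
21 | (2S,3S)-2-(3,4-dihydroxyphenyl)-3-(4-hydroxy-2-oxo-2H-pyran-6-yl)-6-[(E)-2-(4-hydroxyphenyl)ethenyl]-2,3-dihydro-4H-furo[3,2-c]pyran-4-one | O=c1cc(O)cc([C@H]2c3c(cc(/C=C/c4ccc(O)cc4)oc3=O)O[C@@H]2c2ccc(O)c(O)c2)o1 | target

## Step count and least certain steps

Total: 13 steps. Longest linear sequence: 6 steps (10 → 11 → 12 → 13 → 17 → 20 → 21; steps 6, 7, 8, 11, 12, 13).

Step 12 (key step, proposed new method). The most likely failures are benzylation of the pyronate of 9 or of the released sulfinate by the sulfonium salt, which would consume 17 before ylide addition; poor facial selectivity of the ylide towards this unusually reactive acceptor; Michael oligomerisation of the released alkylidene with unreacted pyronate; and base-induced opening of ring B through deprotonation at C3, which would erode C2. Fallback with known chemistry, setting out from 5 (with 6 and 11) and returning at 20: compound 6 is deprotonated at its methyl group with LiN(SiMe3)2 in THF at −78 °C and added to 11, which should give 6-(2-{3,4-bis[(triisopropylsilyl)oxy]phenyl}-2-hydroxyethyl)-4-[2-(trimethylsilyl)ethoxy]-2H-pyran-2-one F1. Catalytic p-TsOH in toluene dehydrates it to 6-[(E)-2-{3,4-bis[(triisopropylsilyl)oxy]phenyl}ethenyl]-4-[2-(trimethylsilyl)ethoxy]-2H-pyran-2-one F2. Mn(OAc)3·2H2O (trivalent manganese, 2.2 equiv) in AcOH at 50–60 °C oxidises 5 to its C3 radical, which adds to the pyranone-bound alkene carbon of F2 (used in excess); the benzylic radical is oxidised to the cation and captured by the enol oxygen. This is the known oxidative dihydrofuran annulation of cyclic 1,3-dicarbonyl compounds with styrenes, and should give the racemic trans compound rac-20 F3. Preparative chromatography of F3 on a chiral stationary phase returns the route to 20.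

Step 5. The likely failure is attack of a second molecule of 5 on the dehydrating carbinol (bis-pyranonylmethane formation) outrunning sulfinate capture, or loss of sulfinate from 9 during purification. Fallback from 5 and 7, returning at 9: thiophenol, a stronger nucleophile, intercepts the Knoevenagel intermediate (PhSH, EtOH, 40 °C) as 4-hydroxy-3-[(phenylsulfanyl){2-oxo-4-[2-(trimethylsilyl)ethoxy]-2H-pyran-6-yl}methyl]-6-[(E)-2-{4-[(triisopropylsilyl)oxy]phenyl}ethenyl]-2H-pyran-2-one F4. Chemoselective S-oxidation (H2O2, catalytic (NH4)6Mo7O24, EtOH, 0 °C) then gives 9.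

Step 4. The likely failures are over-oxidation to the carboxylic acid, incomplete conversion, or acid-induced loss of the 2-(trimethylsilyl)ethyl group at 150 °C. Fallback from 6, returning at 7: condensation of the activated methyl group with Me2NCH(OMe)2 (neat, 100 °C) gives 6-[(E)-2-(dimethylamino)ethenyl]-4-[2-(trimethylsilyl)ethoxy]-2H-pyran-2-one F5. Oxidative cleavage of the enamine double bond with NaIO4 in THF–H2O at rt then gives 7.

Step 11. The likely failure is ionisation and self-condensation of the electron-rich benzylic bromide outrunning S-alkylation of the hindered thiolane, or loss of silyl groups through adventitious HBF4. Fallback from 13 and 16, returning at 20: the tetrafluoroborate is not prepared. Instead 13, 16 (1–2 equiv), 9 and Cs2CO3 are combined in one flask, so that (2S,5S)-1-{3,4-bis[(triisopropylsilyl)oxy]benzyl}-2,5-dimethylthiolan-1-ium bromide F6 forms reversibly and is consumed in situ by deprotonation and annulation, as in one-pot sulfide-mediated ylide reactions of benzyl bromides; this leads directly to 20.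

Step 13. The likely failure is incomplete fragmentation of the 2-(trimethylsilyl)ethyl ether under buffered fluoride; with less buffer, base-mediated epimerisation or ring opening at C3 and oxidation of the catecholate threaten. Fallback from 20, returning at 21: brief acidolysis (CF3CO2H, CH2Cl2, 0 °C) removes the 2-(trimethylsilyl)ethyl group first, giving (2S,3S)-2-{3,4-bis[(triisopropylsilyl)oxy]phenyl}-3-(4-hydroxy-2-oxo-2H-pyran-6-yl)-6-[(E)-2-{4-[(triisopropylsilyl)oxy]phenyl}ethenyl]-2,3-dihydro-4H-furo[3,2-c]pyran-4-one F7. The three silyl ethers are then removed with Bu4NF–AcOH in THF at 0 °C to give 21.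

## Further compounds

F1 | step 12 | 6-(2-{3,4-bis[(triisopropylsilyl)oxy]phenyl}-2-hydroxyethyl)-4-[2-(trimethylsilyl)ethoxy]-2H-pyran-2-one (racemic) | OC(Cc1cc(OCC[Si](C)(C)C)cc(=O)o1)c1ccc(O[Si](C(C)C)(C(C)C)C(C)C)c(O[Si](C(C)C)(C(C)C)C(C)C)c1
F2 | step 12 | 6-[(E)-2-{3,4-bis[(triisopropylsilyl)oxy]phenyl}ethenyl]-4-[2-(trimethylsilyl)ethoxy]-2H-pyran-2-one | O=c1cc(OCC[Si](C)(C)C)cc(/C=C/c2ccc(O[Si](C(C)C)(C(C)C)C(C)C)c(O[Si](C(C)C)(C(C)C)C(C)C)c2)o1
F3 | step 12 | rac-20, racemic trans-2-{3,4-bis[(triisopropylsilyl)oxy]phenyl}-3-{2-oxo-4-[2-(trimethylsilyl)ethoxy]-2H-pyran-6-yl}-6-[(E)-2-{4-[(triisopropylsilyl)oxy]phenyl}ethenyl]-2,3-dihydro-4H-furo[3,2-c]pyran-4-one (ring stereocentres left undefined in the string) | O=c1cc(OCC[Si](C)(C)C)cc(C2c3c(cc(/C=C/c4ccc(O[Si](C(C)C)(C(C)C)C(C)C)cc4)oc3=O)OC2c2ccc(O[Si](C(C)C)(C(C)C)C(C)C)c(O[Si](C(C)C)(C(C)C)C(C)C)c2)o1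
F4 | step 5 | 4-hydroxy-3-[(phenylsulfanyl){2-oxo-4-[2-(trimethylsilyl)ethoxy]-2H-pyran-6-yl}methyl]-6-[(E)-2-{4-[(triisopropylsilyl)oxy]phenyl}ethenyl]-2H-pyran-2-one (racemic) | O=c1cc(OCC[Si](C)(C)C)cc(C(Sc2ccccc2)c2c(O)cc(/C=C/c3ccc(O[Si](C(C)C)(C(C)C)C(C)C)cc3)oc2=O)o1
F5 | step 4 | 6-[(E)-2-(dimethylamino)ethenyl]-4-[2-(trimethylsilyl)ethoxy]-2H-pyran-2-one | CN(C)/C=C/c1cc(OCC[Si](C)(C)C)cc(=O)o1
F6 | step 11 | (2S,5S)-1-{3,4-bis[(triisopropylsilyl)oxy]benzyl}-2,5-dimethylthiolan-1-ium bromide | C[C@H]1CC[C@H](C)[S+]1Cc1ccc(O[Si](C(C)C)(C(C)C)C(C)C)c(O[Si](C(C)C)(C(C)C)C(C)C)c1.[Br-]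
F7 | step 13 | (2S,3S)-2-{3,4-bis[(triisopropylsilyl)oxy]phenyl}-3-(4-hydroxy-2-oxo-2H-pyran-6-yl)-6-[(E)-2-{4-[(triisopropylsilyl)oxy]phenyl}ethenyl]-2,3-dihydro-4H-furo[3,2-c]pyran-4-one | O=c1cc(O)cc([C@H]2c3c(cc(/C=C/c4ccc(O[Si](C(C)C)(C(C)C)C(C)C)cc4)oc3=O)O[C@@H]2c2ccc(O[Si](C(C)C)(C(C)C)C(C)C)c(O[Si](C(C)C)(C(C)C)C(C)C)c2)o1
A1 | alternative 1 | (2S)-2-[3,4-bis(benzyloxy)phenyl]-7-methyl-2,3-dihydro-4H,5H-pyrano[4,3-b]pyran-4,5-dione | Cc1cc2O[C@H](c3ccc(OCc4ccccc4)c(OCc4ccccc4)c3)CC(=O)c2c(=O)o1
A2 | alternative 1 | methyl (2S,3S)-2-[3,4-bis(benzyloxy)phenyl]-6-methyl-4-oxo-2,3-dihydro-4H-furo[3,2-c]pyran-3-carboxylate | COC(=O)[C@H]1c2c(cc(C)oc2=O)O[C@@H]1c1ccc(OCc2ccccc2)c(OCc2ccccc2)c1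
A3 | alternative 2 | (4R,5S)-5-[3,4-bis(tert-butyldimethylsilyloxy)phenyl]-4-[(4-methoxybenzyloxy)methyl]-4,5-dihydrofuran-3-carboxylic acid | COc1ccc(COC[C@H]2C(C(=O)O)=CO[C@@H]2c2ccc(O[Si](C)(C)C(C)(C)C)c(O[Si](C)(C)C(C)(C)C)c2)cc1
A4 | alternative 2 | dimethylsulfoxonium (E)-2-oxo-4-[4-(tert-butyldimethylsilyloxy)phenyl]but-3-enylide | C[S+](C)(=O)[CH-]C(=O)/C=C/c1ccc(O[Si](C)(C)C(C)(C)C)cc1
A5 | alternative 2 | (2S,3R)-2-[3,4-bis(tert-butyldimethylsilyloxy)phenyl]-3-[(4-methoxybenzyloxy)methyl]-6-[(E)-4-(tert-butyldimethylsilyloxy)styryl]-2,3-dihydro-4H-furo[3,2-c]pyran-4-one | COc1ccc(COC[C@H]2c3c(cc(/C=C/c4ccc(O[Si](C)(C)C(C)(C)C)cc4)oc3=O)O[C@@H]2c2ccc(O[Si](C)(C)C(C)(C)C)c(O[Si](C)(C)C(C)(C)C)c2)cc1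
A6 | alternative 3 | (S)-4-benzyl-3-{2-[4-chloro-2-oxo-6-((E)-4-(tert-butyldimethylsilyloxy)styryl)-2H-pyran-3-yl]acetyl}oxazolidin-2-one | O=C(Cc1c(Cl)cc(/C=C/c2ccc(O[Si](C)(C)C(C)(C)C)cc2)oc1=O)N1[C@@H](Cc2ccccc2)COC1=O
A7 | alternative 3 | 3,4-bis(tert-butyldimethylsilyloxy)benzaldehyde | O=Cc1ccc(O[Si](C)(C)C(C)(C)C)c(O[Si](C)(C)C(C)(C)C)c1
A8 | alternative 3 | (S)-4-benzyl-3-{(2S,3S)-2-[3,4-bis(tert-butyldimethylsilyloxy)phenyl]-4-oxo-6-[(E)-4-(tert-butyldimethylsilyloxy)styryl]-2,3-dihydro-4H-furo[3,2-c]pyran-3-carbonyl}oxazolidin-2-one | O=C([C@H]2c3c(cc(/C=C/c4ccc(O[Si](C)(C)C(C)(C)C)cc4)oc3=O)O[C@@H]2c2ccc(O[Si](C)(C)C(C)(C)C)c(O[Si](C)(C)C(C)(C)C)c2)N1[C@@H](Cc2ccccc2)COC1=O
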